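**Strategy.** The nine-membered oxacycle O–C3–C4=C5–C6–C7–C8–C9–C10 (germacrane numbering) is closed last, across C6–C7, by a chromium-mediated intramolecular Barbier (Nozaki–Hiyama–Kishi) allylation. The step exploits the allylic relationship hidden in the α-methylene lactone (C7–C11=C13): a 3-(bromomethyl)butenolide already carrying the 3(2H)-furanone and a Z-enal gives a C13 allylchromium that attacks the C6 aldehyde through C7. One operation unites two natively electrophilic carbons, closes the macrocycle, sets C6 and C7 and unveils the exocyclic methylene. The closed transition state should give the 6-epi alcohol, which an invertive Mitsunobu acylation with (2S,3S)-epoxyangelic acid turns into the target.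

Key step: step 12

Remark: locants follow germacrane numbering (C1 ketone, C2=C3 enol ether, C3–O–C10 bridge, C4=C5 Z-alkene, C6 acyloxy carbon, C7/C8 lactone junction, C9 methylene, C10 quaternary carbon, C11=C13 methylene, C12 lactone carbonyl).

Step 1
Reactants: 1 (R)-citramalic acid [(2R)-2-hydroxy-2-methylbutanedioic acid]
Product: 2 2-[(4R)-2,2,4-trimethyl-5-oxo-1,3-dioxolan-4-yl]acetic acid
Conditions: Me2C(OMe)2, p-TsOH·H2O (cat.), acetone, rt
Reagents that add atoms: 2,2-dimethoxypropane COC(C)(C)OC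
Why: Acid-catalysed transacetalisation ties the tertiary hydroxyl and the adjacent carboxyl into a five-membered 1,3-dioxolan-4-one (acetonide formation) and leaves the CH2CO2H group free; C10 comes unchanged from the chiral pool.

Step 2
Reactants: 2 2-[(4R)-2,2,4-trimethyl-5-oxo-1,3-dioxolan-4-yl]acetic acid; 3 tributyl(prop-1-yn-1-yl)stannane
Product: 5 (5R)-2,2,5-trimethyl-5-(2-oxopent-3-yn-1-yl)-1,3-dioxolan-4-one, via acid chloride 4 (not isolated)
Conditions: (COCl)2, DMF (cat.), CH2Cl2, 0 °C to rt; concentrate; then 3, PdCl2(PPh3)2 (3 mol%), toluene, 60 °C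
Reagents that add atoms: oxalyl chloride ClC(=O)C(=O)Cl (its chlorine is carried only by intermediate 4)
Why: Stille-type acyl cross-coupling of the acid chloride with the alkynylstannane runs under neutral conditions that leave the dioxolanone and the quaternary centre untouched.

Step 3
Reactants: 5 (5R)-2,2,5-trimethyl-5-(2-oxopent-3-yn-1-yl)-1,3-dioxolan-4-one
Product: 7 (3R,5S)-3-hydroxy-3-methyl-5-(prop-1-yn-1-yl)oxolan-2-one, via propargylic alcohol 6 (not isolated)
Conditions: Ru[(S,S)-TsNCH(Ph)CH(Ph)NH](p-cymene) (2 mol%), i-PrOH, rt; concentrate; CSA (10 mol%), CH2Cl2, rt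
Reagents that add atoms: none
Why: Noyori asymmetric transfer hydrogenation of the ynone distinguishes the alkynyl from the alkyl branch and, with the (S,S)-catalyst, should set C8 as the (S)-propargylic alcohol under reagent control; acid then lets the new hydroxyl translactonise onto the dioxolanone carbonyl with loss of acetone.

Step 4
Reactants: 7 (3R,5S)-3-hydroxy-3-methyl-5-(prop-1-yn-1-yl)oxolan-2-one
Product: 8 (3R,5S)-3-hydroxy-3-methyl-5-[(1Z)-prop-1-en-1-yl]oxolan-2-one
Conditions: H2 (1 atm), Lindlar catalyst (Pd on CaCO3 poisoned with Pb(OAc)2), quinoline, EtOAc, rt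
Reagents that add atoms: none
Why: Lindlar semihydrogenation adds hydrogen syn and stops at the Z-alkene, the later metathesis handle; no stereocentre is involved.

Step 5
Reactants: 9 (2Z)-3-methylpent-2-en-4-yn-1-ol
Product: 10 tert-butyl(dimethyl){[(2Z)-3-methylpent-2-en-4-yn-1-yl]oxy}silane
Conditions: TBSCl, imidazole, CH2Cl2, 0 °C to rt
Reagents that add atoms: tert-butyldimethylsilyl chloride CC(C)(C)[Si](C)(C)Cl
Why: Standard silylation of the primary allylic alcohol; the silyl ether keeps the Z-disposed oxygen from adding to the ynone or the furanone later.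

Step 6
Reactants: 10 tert-butyl(dimethyl){[(2Z)-3-methylpent-2-en-4-yn-1-yl]oxy}silane; 8 (3R,5S)-3-hydroxy-3-methyl-5-[(1Z)-prop-1-en-1-yl]oxolan-2-one
Product: 12 (2Z,7R,9S,10Z)-1-{[tert-butyl(dimethyl)silyl]oxy}-7,9-dihydroxy-3,7-dimethyldodeca-2,10-dien-4-yn-6-one, via lithium acetylide 11 (not isolated)
Conditions: 10 (2.4 equiv), n-BuLi (2.3 equiv), THF, −78 °C; then 8, −78 to −40 °C; AcOH, −78 °C
Reagents that add atoms: n-butyllithium [Li]CCCC (lithium is carried only by intermediate 11)
Why: Acetylide addition to a lactone: the first equivalent of 11 deprotonates the tertiary hydroxyl, the second adds once because the lithium lactolate does not collapse before the acidic quench, and ring opening gives the α′-hydroxy ynone; the lactone has no α-hydrogen, so C8 and C10 are untouched.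

Step 7
Reactants: 12 (2Z,7R,9S,10Z)-1-{[tert-butyl(dimethyl)silyl]oxy}-7,9-dihydroxy-3,7-dimethyldodeca-2,10-dien-4-yn-6-one
Product: 13 (2R)-5-[(2Z)-4-{[tert-butyl(dimethyl)silyl]oxy}but-2-en-2-yl]-2-[(2S,3Z)-2-hydroxypent-3-en-1-yl]-2-methylfuran-3(2H)-one
Conditions: Ph3PAuCl (2 mol%), AgOTf (2 mol%), toluene, rt
Reagents that add atoms: none
Why: Gold-catalysed cycloisomerisation of an α′-hydroxy ynone: 5-endo-dig attack of the tertiary C10 hydroxyl on the activated alkyne and protodeauration give the 3(2H)-furanone, while the secondary C8 hydroxyl has no favourable ring size to compete.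

Step 8
Reactants: 13 (2R)-5-[(2Z)-4-{[tert-butyl(dimethyl)silyl]oxy}but-2-en-2-yl]-2-[(2S,3Z)-2-hydroxypent-3-en-1-yl]-2-methylfuran-3(2H)-one; 14 2-(bromomethyl)prop-2-enoic acid
Product: 15 (2S,3Z)-1-[(2R)-5-[(2Z)-4-{[tert-butyl(dimethyl)silyl]oxy}but-2-en-2-yl]-2-methyl-3-oxo-2,3-dihydrofuran-2-yl]pent-3-en-2-yl 2-(bromomethyl)prop-2-enoate
Conditions: 14, DIC, DMAP (10 mol%), CH2Cl2, 0 °C
Reagents that add atoms: none
Why: Steglich-type carbodiimide esterification acylates the only free hydroxyl (C8) at low temperature with catalytic DMAP, which is mild enough to keep the allylic bromide.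

Step 9
Reactants: 15 (2S,3Z)-1-[(2R)-5-[(2Z)-4-{[tert-butyl(dimethyl)silyl]oxy}but-2-en-2-yl]-2-methyl-3-oxo-2,3-dihydrofuran-2-yl]pent-3-en-2-yl 2-(bromomethyl)prop-2-enoate
Product: 16 (2R)-2-{[(2S)-4-(bromomethyl)-5-oxo-2,5-dihydrofuran-2-yl]methyl}-5-[(2Z)-4-{[tert-butyl(dimethyl)silyl]oxy}but-2-en-2-yl]-2-methylfuran-3(2H)-one
Conditions: second-generation Grubbs catalyst, (H2IMes)(PCy3)Cl2Ru=CHPh (5 mol%), CH2Cl2, 40 °C
Reagents that add atoms: none
Why: Ring-closing metathesis between the Z-propenyl group and the 1,1-disubstituted acrylate closes the butenolide (C7=C11) with loss of propene under neutral conditions that do not epimerise the γ-position C8.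

Step 10
Reactants: 16 (2R)-2-{[(2S)-4-(bromomethyl)-5-oxo-2,5-dihydrofuran-2-yl]methyl}-5-[(2Z)-4-{[tert-butyl(dimethyl)silyl]oxy}but-2-en-2-yl]-2-methylfuran-3(2H)-one
Product: 17 (2R)-2-{[(2S)-4-(bromomethyl)-5-oxo-2,5-dihydrofuran-2-yl]methyl}-5-[(2Z)-4-hydroxybut-2-en-2-yl]-2-methylfuran-3(2H)-one
Conditions: HF (48% aq.), MeCN, 0 °C
Reagents that add atoms: none
Why: Acidic fluoride desilylation frees the primary alcohol without a basic or nucleophilic species that could displace the allylic bromide or deprotonate C8.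

Step 11
Reactants: 17 (2R)-2-{[(2S)-4-(bromomethyl)-5-oxo-2,5-dihydrofuran-2-yl]methyl}-5-[(2Z)-4-hydroxybut-2-en-2-yl]-2-methylfuran-3(2H)-one
Product: 18 (2Z)-3-[(5R)-5-{[(2S)-4-(bromomethyl)-5-oxo-2,5-dihydrofuran-2-yl]methyl}-5-methyl-4-oxo-4,5-dihydrofuran-2-yl]but-2-enal
Conditions: Dess–Martin periodinane, NaHCO3, CH2Cl2, 0 °C
Reagents that add atoms: none
Why: Buffered Dess–Martin oxidation of the primary allylic alcohol should give the enal with the Z geometry intact and without a base strong enough to enolise the butenolide.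

Step 12
Reactants: 18 (2Z)-3-[(5R)-5-{[(2S)-4-(bromomethyl)-5-oxo-2,5-dihydrofuran-2-yl]methyl}-5-methyl-4-oxo-4,5-dihydrofuran-2-yl]but-2-enal
Product: 20 (6R,7S,8S,10R)-6-hydroxy-1-oxo-3,10-epoxygermacra-2,4Z,11(13)-trien-12,8-olide (the 6-epi alcohol), via allylchromium dichloride 19 (not isolated)
Conditions: CrCl2 (8 equiv), THF, rt, slow addition of 18 (final 0.002 M); aqueous work-up
Reagents that add atoms: chromium dichloride Cl[Cr]Cl (chromium and chloride are carried only by intermediate 19)
Why: Two equivalents of CrCl2 reduce the allylic C13–Br bond to the C13 allylchromium 19 (trivalent chromium), which adds in SE2′ fashion through C7 to the C6 aldehyde via a closed six-membered transition state with chromium bound to the aldehyde oxygen; this joins the butenolide β-carbon and the aldehyde carbon, both natively electrophilic, and moves the alkene to C11=C13. The closest known reactions are the intramolecular Nozaki–Hiyama–Kishi allylation used for macrocyclisation and the Barbier allylation of aldehydes with 3-(bromomethyl)furan-2(5H)-ones. The nine-membered ring closes in 9-exo-trig mode at the aldehyde (C6–C7 bond) with the butenolide and furanone rings already in place. C7 is controlled by C8: the tether leaves C8 on one face of the planar butenolide and should reach C7 on the opposite face, because same-face closure would force C6 and C9 to eclipse in a ring that already holds the rigid transoid C10–O–C3–C4 unit and the Z-C4=C5 bond; this gives the trans-fused lactone. C6 is controlled by the chair-like transition state: the ring-locked allyl geometry (C8 trans to C13) and the s-trans Z-enal with C5 pseudo-equatorial lead to the anti adduct, the 6R alcohol, which the last step inverts. The step needs γ- over α-attack of the allyl unit, 1,2-addition to the enal and ring closure over oligomerisation, which the chromium chelate and slow addition at high dilution should secure.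

Step 13
Reactants: 21 angelic acid [(2Z)-2-methylbut-2-enoic acid]
Product: 22 (2Z)-2-methylbut-2-en-1-ol
Conditions: LiAlH4, Et2O, 0 °C
Reagents that add atoms: none
Why: Hydride reduction of the carboxylic acid gives the allylic alcohol with the Z-alkene unchanged.

Step 14
Reactants: 22 (2Z)-2-methylbut-2-en-1-ol
Product: 23 [(2R,3S)-2,3-dimethyloxiran-2-yl]methanol
Conditions: Ti(OiPr)4 (10 mol%), D-(−)-diethyl tartrate (12 mol%), t-BuOOH, 4 Å MS, CH2Cl2, −20 °C
Reagents that add atoms: tert-butyl hydroperoxide CC(C)(C)OO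
Why: Sharpless asymmetric epoxidation: the titanium–D-(−)-tartrate complex should deliver oxygen to the alkene face that gives the (2R,3S)-epoxy alcohol, and the trans relationship of the two methyl groups follows from the Z-alkene.

Step 15
Reactants: 23 [(2R,3S)-2,3-dimethyloxiran-2-yl]methanol
Product: 24 (2S,3S)-2,3-dimethyloxirane-2-carboxylic acid
Conditions: RuCl3·xH2O (2 mol%), NaIO4, MeCN/EtOAc/H2O, rt
Reagents that add atoms: sodium periodate [Na+].[O-]I(=O)(=O)=O; water O
Why: Catalytic RuO4 oxidation of the primary alcohol to the carboxylic acid leaves the epoxide and its stereocentres untouched (the descriptor at C2 changes only through CIP priorities).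

Step 16
Reactants: 20 (6R,7S,8S,10R)-6-hydroxy-1-oxo-3,10-epoxygermacra-2,4Z,11(13)-trien-12,8-olide; 24 (2S,3S)-2,3-dimethyloxirane-2-carboxylic acid
Product: 25 (6S,7R,8S,10R)-6-{[(2S,3S)-2,3-dimethyloxiran-2-yl]carbonyloxy}-1-oxo-3,10-epoxygermacra-2,4Z,11(13)-trien-12,8-olide (target CNP0258430.4)
Conditions: PPh3 and DIAD premixed in THF at 0 °C, then 24 and 20, toluene/THF, 0 °C to rt
Reagents that add atoms: none
Why: Mitsunobu esterification: the carboxylate displaces the C6 oxyphosphonium by SN2 with inversion (6R to 6S), SN1 or SN2′ escape being disfavoured because the allylic system belongs to the electron-poor dienone; preforming the betaine keeps free phosphine away from the α-methylene lactone.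

**Compound list**

1 | (R)-citramalic acid | OC(=O)C[C@@](C)(O)C(=O)O | starting material
2 | 2-[(4R)-2,2,4-trimethyl-5-oxo-1,3-dioxolan-4-yl]acetic acid | OC(=O)C[C@@]1(C)OC(C)(C)OC1=O | intermediate
3 | tributyl(prop-1-yn-1-yl)stannane | CC#C[Sn](CCCC)(CCCC)CCCC | starting material
4 | 2-[(4R)-2,2,4-trimethyl-5-oxo-1,3-dioxolan-4-yl]acetyl chloride | ClC(=O)C[C@@]1(C)OC(C)(C)OC1=O | intermediate (not isolated)
5 | (5R)-2,2,5-trimethyl-5-(2-oxopent-3-yn-1-yl)-1,3-dioxolan-4-one | CC#CC(=O)C[C@@]1(C)OC(C)(C)OC1=O | intermediate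
6 | (5R)-5-[(2S)-2-hydroxypent-3-yn-1-yl]-2,2,5-trimethyl-1,3-dioxolan-4-one | CC#C[C@@H](O)C[C@@]1(C)OC(C)(C)OC1=O | intermediate (not isolated)
7 | (3R,5S)-3-hydroxy-3-methyl-5-(prop-1-yn-1-yl)oxolan-2-one | CC#C[C@@H]1C[C@@](C)(O)C(=O)O1 | intermediate
8 | (3R,5S)-3-hydroxy-3-methyl-5-[(1Z)-prop-1-en-1-yl]oxolan-2-one | C/C=C\[C@@H]1C[C@@](C)(O)C(=O)O1 | intermediate
9 | (2Z)-3-methylpent-2-en-4-yn-1-ol | C#C/C(C)=C\CO | starting material
10 | tert-butyl(dimethyl){[(2Z)-3-methylpent-2-en-4-yn-1-yl]oxy}silane | C#C/C(C)=C\CO[Si](C)(C)C(C)(C)C | intermediate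
11 | lithium acetylide of 10 | [Li]C#C/C(C)=C\CO[Si](C)(C)C(C)(C)C | intermediate (not isolated)
12 | (2Z,7R,9S,10Z)-1-{[tert-butyl(dimethyl)silyl]oxy}-7,9-dihydroxy-3,7-dimethyldodeca-2,10-dien-4-yn-6-one | C/C=C\[C@@H](O)C[C@@](C)(O)C(=O)C#C/C(C)=C\CO[Si](C)(C)C(C)(C)C | intermediate
13 | (2R)-5-[(2Z)-4-{[tert-butyl(dimethyl)silyl]oxy}but-2-en-2-yl]-2-[(2S,3Z)-2-hydroxypent-3-en-1-yl]-2-methylfuran-3(2H)-one | C/C=C\[C@@H](O)C[C@@]1(C)OC(=CC1=O)/C(C)=C\CO[Si](C)(C)C(C)(C)C | intermediate
14 | 2-(bromomethyl)prop-2-enoic acid | C=C(CBr)C(=O)O | starting material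
15 | 2-(bromomethyl)acrylate of 13 at the C8 hydroxyl | C/C=C\[C@@H](OC(=O)C(=C)CBr)C[C@@]1(C)OC(=CC1=O)/C(C)=C\CO[Si](C)(C)C(C)(C)C | intermediate
16 | (2R)-2-{[(2S)-4-(bromomethyl)-5-oxo-2,5-dihydrofuran-2-yl]methyl}-5-[(2Z)-4-{[tert-butyl(dimethyl)silyl]oxy}but-2-en-2-yl]-2-methylfuran-3(2H)-one | BrCC1=C[C@H](C[C@@]2(C)OC(=CC2=O)/C(C)=C\CO[Si](C)(C)C(C)(C)C)OC1=O | intermediate
17 | (2R)-2-{[(2S)-4-(bromomethyl)-5-oxo-2,5-dihydrofuran-2-yl]methyl}-5-[(2Z)-4-hydroxybut-2-en-2-yl]-2-methylfuran-3(2H)-one | BrCC1=C[C@H](C[C@@]2(C)OC(=CC2=O)/C(C)=C\CO)OC1=O | intermediate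
18 | (2Z)-3-[(5R)-5-{[(2S)-4-(bromomethyl)-5-oxo-2,5-dihydrofuran-2-yl]methyl}-5-methyl-4-oxo-4,5-dihydrofuran-2-yl]but-2-enal | BrCC1=C[C@H](C[C@@]2(C)OC(=CC2=O)/C(C)=C\C=O)OC1=O | intermediate
19 | C13 allylchromium dichloride from 18 (trivalent chromium) | Cl[Cr](Cl)CC1=C[C@H](C[C@@]2(C)OC(=CC2=O)/C(C)=C\C=O)OC1=O | intermediate (not isolated)
20 | (6R,7S,8S,10R)-6-hydroxy-1-oxo-3,10-epoxygermacra-2,4Z,11(13)-trien-12,8-olide (6-epi alcohol; C7 has the same spatial arrangement as in 25, the label differs only through CIP priorities) | C=C1C(=O)O[C@H]2C[C@@]3(C)OC(=CC3=O)/C(C)=C\[C@@H](O)[C@H]12 | intermediate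
21 | angelic acid | C/C=C(/C)C(=O)O | starting material
22 | (2Z)-2-methylbut-2-en-1-ol | C/C=C(/C)CO | intermediate
23 | [(2R,3S)-2,3-dimethyloxiran-2-yl]methanol | OC[C@@]1(C)O[C@H]1C | intermediate
24 | (2S,3S)-2,3-dimethyloxirane-2-carboxylic acid | OC(=O)[C@@]1(C)O[C@H]1C | intermediate
25 | CNP0258430.4 | C=C1C(=O)O[C@H]2C[C@@]3(C)OC(=CC3=O)/C(C)=C\[C@H](OC(=O)[C@@]3(C)O[C@H]3C)[C@H]12 | target

**Step count.** 16 steps in total. The longest linear sequence is 12 steps (steps 1–4, 6–12 and 16, from (R)-citramalic acid).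

**Steps most likely to fail**

Step 12. Ring closure may be outrun by intermolecular coupling or by protonation of the allylchromium, the aldehyde may approach C7 on the face syn to C9 (cis-fused lactone), or the enal may lose its Z geometry before closure. The fallback makes the C6–C7 bond intermolecularly and closes the same ring by metathesis at C4=C5; it sets out from lactone 8 and comes back at alcohol 20. Addition of lithiated 2-methylbut-1-en-3-yne to 8 (as in step 6) should give the isopropenyl diol ynone F1. Gold-catalysed cycloisomerisation then gives the isopropenyl furanone F2, esterification with 14 the bromomethylacrylate F3, and ring-closing metathesis the bromomethylbutenolide F4. Barbier allylation of acrolein with F4 (Zn dust, THF/aq. NH4Cl, 0 °C) is expected to occur anti to the γ-substituent through a chair transition state and give the anti homoallylic alcohol F5. Ring-closing metathesis between its isopropenyl and vinyl groups (second-generation Hoveyda–Grubbs catalyst, (H2IMes)Cl2Ru=CH(2-i-PrOC6H4), toluene, 80 °C, 0.001 M) closes the nine-membered ring as the ring-enforced Z-alkene and gives 20.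

Step 16. The oxyphosphonium may eliminate toward C6=C7, react with allylic transposition, or resist attack by the hindered α-quaternary carboxylate. The fallback replaces substitution by a redox inversion followed by acylation with retention; it sets out from 20 and comes back at 25. Dess–Martin oxidation gives the C6 ketone F6. A 1,2-reduction (NaBH4, CeCl3·7H2O, MeOH, −78 °C, or the matching enantiomer of the Me-CBS oxazaborolidine with catecholborane if the ring bias is wrong) gives the 6S alcohol F7. Yamaguchi esterification with 24 (2,4,6-trichlorobenzoyl chloride, Et3N, then DMAP, toluene) gives 25. F7 is also the alcohol that a boat-type closure in step 12 would deliver, and it would then be acylated directly.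

Step 10. Under acid the freed cis-disposed hydroxyl may add to C3 of the furanone, and the allylic bromide may be lost by solvolysis. The fallback installs the aldehyde before the bromide; it sets out from 13 and comes back at 18. Bu4NF/AcOH (THF, 0 °C), used before any bromide is present, gives the diol F8. TEMPO (cat.)/PhI(OAc)2 oxidises the primary allylic alcohol in preference to the secondary one and gives the hydroxy enal F9. Esterification with 14 (as in step 8) gives the bromomethylacrylate F10, and ring-closing metathesis (as in step 9) gives 18.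

**Further compounds**

F1 | step 12 | (6R,8S,9Z)-6,8-dihydroxy-2,6-dimethylundeca-1,9-dien-3-yn-5-one | C/C=C\[C@@H](O)C[C@@](C)(O)C(=O)C#CC(C)=C
F2 | step 12 | (2R)-2-[(2S,3Z)-2-hydroxypent-3-en-1-yl]-2-methyl-5-(prop-1-en-2-yl)furan-3(2H)-one | C/C=C\[C@@H](O)C[C@@]1(C)OC(=CC1=O)C(C)=C
F3 | step 12 | 2-(bromomethyl)acrylate of F2 at the C8 hydroxyl | C/C=C\[C@@H](OC(=O)C(=C)CBr)C[C@@]1(C)OC(=CC1=O)C(C)=C
F4 | step 12 | (2R)-2-{[(2S)-4-(bromomethyl)-5-oxo-2,5-dihydrofuran-2-yl]methyl}-2-methyl-5-(prop-1-en-2-yl)furan-3(2H)-one | BrCC1=C[C@H](C[C@@]2(C)OC(=CC2=O)C(C)=C)OC1=O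
F5 | step 12 | anti Barbier adduct of F4 and acrolein (trans-4,5-disubstituted 3-methyleneoxolan-2-one with a 1-hydroxyprop-2-en-1-yl group at C7) | C=C1C(=O)O[C@@H](C[C@@]2(C)OC(=CC2=O)C(C)=C)[C@@H]1[C@H](O)C=C
F6 | step 16 | (7R,8S,10R)-1,6-dioxo-3,10-epoxygermacra-2,4Z,11(13)-trien-12,8-olide | C=C1C(=O)O[C@H]2C[C@@]3(C)OC(=CC3=O)/C(C)=C\C(=O)[C@H]12
F7 | step 16 | (6S,7S,8S,10R)-6-hydroxy-1-oxo-3,10-epoxygermacra-2,4Z,11(13)-trien-12,8-olide | C=C1C(=O)O[C@H]2C[C@@]3(C)OC(=CC3=O)/C(C)=C\[C@H](O)[C@H]12
F8 | step 10 | (2R)-5-[(2Z)-4-hydroxybut-2-en-2-yl]-2-[(2S,3Z)-2-hydroxypent-3-en-1-yl]-2-methylfuran-3(2H)-one | C/C=C\[C@@H](O)C[C@@]1(C)OC(=CC1=O)/C(C)=C\CO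
F9 | step 10 | (2Z)-3-{(5R)-5-[(2S,3Z)-2-hydroxypent-3-en-1-yl]-5-methyl-4-oxo-4,5-dihydrofuran-2-yl}but-2-enal | C/C=C\[C@@H](O)C[C@@]1(C)OC(=CC1=O)/C(C)=C\C=O
F10 | step 10 | 2-(bromomethyl)acrylate of F9 at the C8 hydroxyl | C/C=C\[C@@H](OC(=O)C(=C)CBr)C[C@@]1(C)OC(=CC1=O)/C(C)=C\C=O
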